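**Convention.** The oxolane atoms are O1, C2 (aryl-bearing), C3, C4, C5; C6 is the CH2O carbon on C3 and C7 the benzylic carbon on C4. These labels are kept for the open-chain intermediates. Ar = 4-(benzyloxy)-3-methoxyphenyl.

## The problem

Olivil monoacetate is a single oxolane with three contiguous stereocentres, (2S,3R,4S). C2 carries a 4-hydroxy-3-methoxyphenyl group, C3 carries the acetoxymethyl carbon C6 trans to it, and C4 is a fully substituted carbinol whose benzylic carbon C7 is cis and whose hydroxyl is trans to C6. C2 and C3 form an aldol pair and can be set reliably by an auxiliary. C4 is the hard centre: a quaternary carbinol next to the ring CH2 (C5) that must be placed relative to C3 and cannot be corrected later by epimerisation. The C2–O1 bond is a benzylic ether para to an oxygen substituent. Acid ionises it, which scrambles C2 and, once C7 is a methylene group, lets the electron-rich C7 aryl ring close onto C2 to an aryltetralin; hydrogenation can also cleave it. A cation at C7 is equally unwelcome, because it sits beside the C4 oxygen (ring-enlarging pinacol-type shift) and within reach of the C6 oxygen (furofuran closure). The primary acetate has to be put on while both phenols are masked and must not meet base afterwards. The opening lies at C4: it holds an oxygen and the CH2 group C5 that is also bonded to O1, so O1–C5H2 and the C4 oxygen are the two ends of a formaldehyde acetal on the C2 oxygen. A shift of C5 from the outer acetal oxygen to C4 would create C4–O, C4–C5 and the ring from a protecting group.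

## Retrosynthesis

**Phenols and acetate (26 ⇐ 25 ⇐ 24).** The two O–benzyl bonds are cut last, so 26 comes from the dibenzyl ether 25 by hydrogenolysis, the one deprotection that spares the acetate and needs no acid or base. The acetyl C–O bond is cut next: in diol 24 only the primary C6 hydroxyl can be acylated, because the C4 hydroxyl is tertiary and the phenols are still ethers. The forward steps need only chemoselectivity.

**C7 oxidation level (24 ⇐ 22 ⇐ 21 ⇐ 20 ⇐ 19).** The C7 methylene is traced back to an aryl ketone, which the key step needs to stabilise the carbenoid and the ylide. The C7–O bond is removed by a radical path through the cyclic thionocarbonate 22 of diol 21. An ionic hydrogenation is avoided because a C7 cation invites ring enlargement and capture by O6, and because acid at the methylene stage opens C2–O1. The 2-(trimethylsilyl)ethyl ether left on C4 by the key step is cut at the ketone stage (19 to 20), when the C7 aryl ring is deactivated by the carbonyl group. The tert-butyldiphenylsilyl ether on C6 is chosen to survive that Lewis acid.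

**Key disconnection (19 ⇐ 17).** The C4–C5 and C4–O bonds are cut together, which opens the oxolane to the acyclic α-diazo aryl ketone 17 carrying a 2-(trimethylsilyl)ethoxymethyl ether on the C2 oxygen. The neighbouring cuts (O1–C5 etherification, or C2–O1 closure onto a benzylic cation) both require the quaternary C4 carbinol to be set in an open chain. This cut removes the ring, the quaternary centre and both heteroatom bonds at C4 in one step, and leaves a precursor with two stereocentres and no quaternary carbon. The forward reaction must form the ylide faster than a hydride shift or C–H insertion, must move C5 and not the silylethyl group, and must deliver C5 to the correct face of C4.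

**Diazo ketone and C7–aryl bond (17 ⇐ 15 ⇐ 14 ⇐ 10 + 12).** The diazo group is removed to give ketone 15, which only C4 can enolise. The C7–aryl bond is then cut to aldehyde 10 and the aryllithium 13 derived from bromide 12 (made from phenol 11). Exactly two carbons must lie between C3 and the aryl ring. An aryl-alkynoyl chain one carbon longer would place the ketone one atom too far out after hydration, so C7 is carried as the aldehyde of a cleaved allyl group.

**Protecting-group pattern (10 ⇐ 9 ⇐ 7 ⇐ 6 ⇐ 5).** Cutting the C7=O back to a terminal alkene gives 9. The acetal on the C2 oxygen (from chloride 8) and the silyl ether on C6 are removed in turn to diol 6. The acetal must sit on the C2 oxygen, where its outer oxygen can reach C4 through a six-membered ring. The C6 oxygen is given a bulky silyl group that could only form a four-membered ylide. Diol 6 is the reduced form of aldol adduct 5.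

**C2–C3 bond (5 ⇐ 3 + 4; 3 ⇐ 1 + 2).** The C2–C3 bond is cut by an Evans syn-aldol reaction between imide 3 and aldehyde 4. The syn pair from the (S)-auxiliary 1 maps onto the 2,3-trans oxolane with the natural absolute configuration. Imide 3 comes from 1 and acid chloride 2. Both new stereocentres are set in a reaction with a long record for aryl aldehydes.

## Roads not taken

**Alternative 1:** The oxolane is kept and the cut is made at C7–aryl and C4–O, giving the 4-methylidene oxolane A2 and the arylhydrazine A3. In the forward step MnO2 converts A3 to an aryl radical, which adds to the exocyclic CH2 (the future C7). The tertiary C4 radical is trapped by O2 and the hydroperoxide is reduced in the same flask by PPh3, giving A1. A1 is the same compound as 25 and is one hydrogenolysis from the target.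
- Merits: C7 arrives at the methylene level, no diazo compound or deoxygenation sequence is needed, and the route would be roughly half as long.
- Weak points: the C4 configuration is decided when O2, a very small trap, meets a planar tertiary radical. One face is flanked by the C3 acetoxymethyl group and the other by the C2 aryl group across the ring, so little face preference can be expected. The donor-substituted aryl radical is also poorly matched to an unactivated 1,1-dialkyl alkene that cannot be used in excess, and hydrogen abstraction from C2–H or the OCH2Ph groups competes.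
- Comparison: in step count this road is better. The chosen plan sets against it that both new bonds at C4 are delivered through a tether inside a ring, so the face is fixed by C3 and not left to an intermolecular trap.

**Alternative 2:** The cut goes through C2–C3 and C4–C5, so the whole ring is assembled from the α-silyl chloro ether A6 and the (E)-enol acetate A5. Fluoride turns A6 into a non-stabilised carbonyl ylide, which adds across A5 in a [3+2] cycloaddition to give A4.
- Merits: this is the most convergent road. The C3/C4 relationship follows stereospecifically from the alkene geometry, and the tertiary oxygen enters as an acetate that could later migrate to O6.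
- Weak points: three selectivities rest on a dipolarophile class with no record for this dipole. These are regiochemistry (the aryl-bearing terminus must bond to C3), endo/exo selectivity (C2 aryl trans to the C3 acyl group) and absolute configuration, since neither partner is chiral. The trisubstituted, donor-substituted alkene is a sluggish acceptor, so collapse or dimerisation of the ylide competes. The imide must then be reduced beside a tertiary acetate.
- Comparison: on paper this is shorter and more convergent. The chosen plan sets against it an aldol of proven reliability for C2/C3, which leaves only one stereocentre to the untested step.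

**Alternative 3:** The cut is at C4–C7 with the C4 oxygen as a ketone. The precursor is the 4-oxo-oxolane A8, whose C6 oxygen carries the future C7 as a 4-(benzyloxy)-3-methoxybenzyl ether. On irradiation the excited C4 ketone abstracts a benzylic ether hydrogen (a 1,6-transfer, because the γ position is oxygen). The 1,5-biradical then forms C4–C7, giving the cis-fused furofuran A7 with a bridgehead hydroxyl.
- Merits: as in the chosen plan, C4 is set by a tether. The second ring can only be cis-fused, which puts C7 cis and OH trans to C6. C7 arrives with its aryl group, so only hydrogenolysis of the temporary C7–O6 bond separates A7 from the olivil skeleton.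
- Weak points: α-alkoxy ketones such as A8 are prone to α-cleavage at C4–C5, and the electron-rich arenes can quench the excited ketone by charge transfer. Two benzylic C–O bonds (C7–O6 and C2–O1) must then be told apart in a hydrogenolysis. That is why the C2 aryl group has to carry a deactivating mesylate, which must later be removed beside a base-labile acetate.
- Comparison: its endgame is probably shorter than the deoxygenation sequence used here. The chosen plan sets against it a thermal catalytic step with close relatives and no need to discriminate between benzylic C–O bonds.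

Key step: step 11

Assumption: compounds 1, 2, 4, 8 and 11 are taken as catalogue chemicals, and the C7 carbinol centres of 14, 21 and 22 are carried as epimer mixtures because C7 ends as a ketone or a methylene group.

## Route

Step 1
Reactants: 1 (S)-4-benzyloxazolidin-2-one; 2 pent-4-enoyl chloride
Product: 3 (S)-4-benzyl-3-(pent-4-enoyl)oxazolidin-2-one
Conditions: n-BuLi, THF, −78 °C; then 2, −78 → 0 °C
Reagents that add atoms: none
Why: N-acylation of the lithiated oxazolidinone by an acid chloride, the standard preparation of an acyl oxazolidinone; no stereocentre is formed or endangered.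

Step 2
Reactants: 3 (S)-4-benzyl-3-(pent-4-enoyl)oxazolidin-2-one; 4 4-(benzyloxy)-3-methoxybenzaldehyde
Product: 5 (S)-4-benzyl-3-{(S)-2-[(S)-[4-(benzyloxy)-3-methoxyphenyl](hydroxy)methyl]pent-4-enoyl}oxazolidin-2-one
Conditions: Bu2BOTf, iPr2NEt, CH2Cl2, 0 °C; 4, −78 → 0 °C; then pH 7 buffer, MeOH, H2O2, 0 °C
Reagents that add atoms: none
Why: Evans syn-aldol reaction: soft enolisation gives the Z-boron enolate, which adds to the aldehyde through a closed chair transition state on the face away from the auxiliary benzyl group; this sets C3 and C2 together (both S in 5) as the syn pair that becomes the 2,3-trans relationship of the oxolane.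

Step 3
Reactants: 5 (S)-4-benzyl-3-{(S)-2-[(S)-[4-(benzyloxy)-3-methoxyphenyl](hydroxy)methyl]pent-4-enoyl}oxazolidin-2-one
Product: 6 (1S,2R)-1-[4-(benzyloxy)-3-methoxyphenyl]-2-(prop-2-en-1-yl)propane-1,3-diol
Conditions: LiBH4, MeOH (1 equiv), THF, 0 °C
Reagents that add atoms: none
Why: Reductive cleavage of the acyl oxazolidinone at the exocyclic carbonyl gives the primary C6 alcohol and returns the auxiliary; the conditions neither epimerise C3 nor promote retro-aldol cleavage.

Step 4
Reactants: 6 (1S,2R)-1-[4-(benzyloxy)-3-methoxyphenyl]-2-(prop-2-en-1-yl)propane-1,3-diol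
Product: 7 (1S,2R)-1-[4-(benzyloxy)-3-methoxyphenyl]-2-{[(tert-butyldiphenylsilyl)oxy]methyl}pent-4-en-1-ol
Conditions: TBDPSCl, imidazole, CH2Cl2, 0 °C → rt
Reagents that add atoms: tert-butyl(chloro)diphenylsilane, CC(C)(C)[Si](Cl)(c1ccccc1)c1ccccc1
Why: Silylation with a bulky chlorosilane takes the primary C6 hydroxyl in preference to the hindered secondary benzylic one; this silyl ether is chosen because it later has to survive an aryllithium, BF3·OEt2 and radical conditions.

Step 5
Reactants: 7 (1S,2R)-1-[4-(benzyloxy)-3-methoxyphenyl]-2-{[(tert-butyldiphenylsilyl)oxy]methyl}pent-4-en-1-ol; 8 2-(trimethylsilyl)ethoxymethyl chloride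
Product: 9 tert-butyl{[(2R)-2-{(S)-[4-(benzyloxy)-3-methoxyphenyl]{[2-(trimethylsilyl)ethoxy]methoxy}methyl}pent-4-en-1-yl]oxy}diphenylsilane
Conditions: iPr2NEt, Bu4NI (cat.), CH2Cl2, 40 °C
Reagents that add atoms: none
Why: Williamson-type alkylation of the secondary alcohol with the chloromethyl ether under amine base (iodide catalysis) installs the formaldehyde acetal whose CH2 becomes C5; no stereocentre is touched.

Step 6
Reactants: 9 tert-butyl{[(2R)-2-{(S)-[4-(benzyloxy)-3-methoxyphenyl]{[2-(trimethylsilyl)ethoxy]methoxy}methyl}pent-4-en-1-yl]oxy}diphenylsilane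
Product: 10 (3R,4S)-4-[4-(benzyloxy)-3-methoxyphenyl]-3-{[(tert-butyldiphenylsilyl)oxy]methyl}-4-{[2-(trimethylsilyl)ethoxy]methoxy}butanal
Conditions: OsO4 (cat.), NaIO4, 2,6-lutidine, dioxane/H2O, rt
Reagents that add atoms: osmium tetroxide, O=[Os](=O)(=O)=O (delivers the aldehyde oxygen and is reoxidised by sodium periodate, [Na+].[O-]I(=O)(=O)=O)
Why: Lemieux–Johnson oxidation: catalytic dihydroxylation of the terminal alkene and periodate cleavage give the C7 aldehyde with loss of the terminal carbon; 2,6-lutidine suppresses over-oxidation, and the method spares the electron-rich arenes that ozone would attack.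

Step 7
Reactants: 11 4-bromo-2-methoxyphenol
Product: 12 1-(benzyloxy)-4-bromo-2-methoxybenzene
Conditions: BnBr, K2CO3, DMF, rt
Reagents that add atoms: benzyl bromide, BrCc1ccccc1
Why: Williamson ether synthesis on the phenoxide; the benzyl ether matches the protecting group of the other ring so that both fall in the last step.

Step 8
Reactants: 12 1-(benzyloxy)-4-bromo-2-methoxybenzene; 10 (3R,4S)-4-[4-(benzyloxy)-3-methoxyphenyl]-3-{[(tert-butyldiphenylsilyl)oxy]methyl}-4-{[2-(trimethylsilyl)ethoxy]methoxy}butanal
Product: 14 (3R,4S)-1,4-bis[4-(benzyloxy)-3-methoxyphenyl]-3-{[(tert-butyldiphenylsilyl)oxy]methyl}-4-{[2-(trimethylsilyl)ethoxy]methoxy}butan-1-ol as both C1 epimers, via [4-(benzyloxy)-3-methoxyphenyl]lithium 13 (not isolated)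
Conditions: 12, n-BuLi, THF, −78 °C; then 10, −78 °C; H2O
Reagents that add atoms: none
Why: Bromine–lithium exchange gives the aryllithium, which adds to the aldehyde faster than it deprotonates it at −78 °C; the new C7 carbinol centre is not controlled and need not be, since it is oxidised in the next step.

Step 9
Reactants: 14 (3R,4S)-1,4-bis[4-(benzyloxy)-3-methoxyphenyl]-3-{[(tert-butyldiphenylsilyl)oxy]methyl}-4-{[2-(trimethylsilyl)ethoxy]methoxy}butan-1-ol
Product: 15 (3R,4S)-1,4-bis[4-(benzyloxy)-3-methoxyphenyl]-3-{[(tert-butyldiphenylsilyl)oxy]methyl}-4-{[2-(trimethylsilyl)ethoxy]methoxy}butan-1-one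
Conditions: Dess–Martin periodinane, CH2Cl2, rt
Reagents that add atoms: none
Why: Dess–Martin oxidation of the secondary benzylic alcohol to the aryl ketone under near-neutral conditions; C3 is β to the new carbonyl and cannot epimerise.

Step 10
Reactants: 15 (3R,4S)-1,4-bis[4-(benzyloxy)-3-methoxyphenyl]-3-{[(tert-butyldiphenylsilyl)oxy]methyl}-4-{[2-(trimethylsilyl)ethoxy]methoxy}butan-1-one
Product: 17 (3R,4S)-1,4-bis[4-(benzyloxy)-3-methoxyphenyl]-3-{[(tert-butyldiphenylsilyl)oxy]methyl}-2-diazo-4-{[2-(trimethylsilyl)ethoxy]methoxy}butan-1-one, via trifluoroacetyl ketone 16 (not isolated)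
Conditions: LiN(SiMe3)2, THF, −78 °C; CF3CO2CH2CF3; dilute aq HCl quench, 0 °C; then MsN3, Et3N, H2O, MeCN, rt
Reagents that add atoms: methanesulfonyl azide, CS(=O)(=O)N=[N+]=[N-]
Why: Detrifluoroacetylative (Regitz-type deacylative) diazo transfer: the lithium enolate, which can only form at C4, is C-acylated by the trifluoroacetate ester, and the activated 1,3-diketone takes the diazo group from the sulfonyl azide with loss of the trifluoroacetyl group as the N-sulfonyl amide; no leaving group sits β to the enolate and C3 is not affected.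

Step 11
Reactants: 17 (3R,4S)-1,4-bis[4-(benzyloxy)-3-methoxyphenyl]-3-{[(tert-butyldiphenylsilyl)oxy]methyl}-2-diazo-4-{[2-(trimethylsilyl)ethoxy]methoxy}butan-1-one
Product: 19 {(3S,4R,5S)-5-[4-(benzyloxy)-3-methoxyphenyl]-4-{[(tert-butyldiphenylsilyl)oxy]methyl}-3-[2-(trimethylsilyl)ethoxy]oxolan-3-yl}[4-(benzyloxy)-3-methoxyphenyl]methanone, via oxonium ylide 18 (not isolated)
Conditions: Rh2(O2CCPh3)4 (1 mol %), CH2Cl2, −40 °C → rt, slow addition of 17
Reagents that add atoms: none
Why: Proposed new method: loss of N2 gives an electrophilic rhodium carbenoid at C4, which is captured by the outer acetal oxygen through a six-membered ring (O1 and the silyl ether oxygen could only close four-membered rings) to the oxonium ylide 18, stabilised as the aroyl enolate; the O–C5 bond of the ylide then breaks to a caged pair (a radical or oxocarbenium centre at C5, still tied to C2 through O1, and the C4 radical or enolate) that recombines at C4, a [1,2]-Stevens shift that forms C4–C5, leaves the silylethoxy oxygen on C4 and contracts the six-membered ylide to the oxolane. The closest known reaction type is carbenoid-derived oxonium ylide formation at an acetal oxygen of a cyclic acetal followed by [1,2]-shift of the acetal carbon; the untested part is the use of the CH2 of an acyclic alkoxymethyl ether as a ring-contracting migrating group on an alkyl-substituted carbenoid. The oxolane closes by ring contraction, the C4–C5 bond joining a tethered pair in a five-membered ring (formally 5-exo at the enolate carbon and 5-endo at the O1=C5 unit, a constraint that does not bind a caged recombination). C4 is the only new stereocentre and is set by the substrate: in the chair-like ylide with the C2 aryl and C3 silyloxymethyl groups equatorial, C5 lies on the axial side of C4 and bonds to that lobe with least motion, which puts the ether oxygen trans and the aroyl carbon cis to C6. Three selectivities are needed: ylide formation over 1,2-hydride shift from C3–H and over 1,5-insertion into the acetal C–H, for which the bulky triphenylacetate ligands and low temperature are chosen and the Lewis-basic oxygen in a six-membered array is the fastest trap; migration of C5 over the primary silylethyl group, secured by the second oxygen on C5; and face selectivity, secured by the tether.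

Step 12
Reactants: 19 {(3S,4R,5S)-5-[4-(benzyloxy)-3-methoxyphenyl]-4-{[(tert-butyldiphenylsilyl)oxy]methyl}-3-[2-(trimethylsilyl)ethoxy]oxolan-3-yl}[4-(benzyloxy)-3-methoxyphenyl]methanone
Product: 20 [(3S,4R,5S)-5-[4-(benzyloxy)-3-methoxyphenyl]-4-{[(tert-butyldiphenylsilyl)oxy]methyl}-3-hydroxyoxolan-3-yl][4-(benzyloxy)-3-methoxyphenyl]methanone
Conditions: BF3·OEt2, CH2Cl2, −20 → 0 °C
Reagents that add atoms: none
Why: Lewis acid cleavage of a 2-(trimethylsilyl)ethyl ether: coordination of BF3 to the ether oxygen triggers β-silyl fragmentation to ethene and Me3SiF, while ionisation of C4–O is blocked by the adjacent carbonyl; it is done at the ketone stage because the aroyl ring is too electron-poor to attack C2 should the benzylic C2–O1 bond open reversibly, and the bulky silyl ether and aryl benzyl ethers tolerate the conditions.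

Step 13
Reactants: 20 [(3S,4R,5S)-5-[4-(benzyloxy)-3-methoxyphenyl]-4-{[(tert-butyldiphenylsilyl)oxy]methyl}-3-hydroxyoxolan-3-yl][4-(benzyloxy)-3-methoxyphenyl]methanone
Product: 21 (3S,4R,5S)-5-[4-(benzyloxy)-3-methoxyphenyl]-3-{[4-(benzyloxy)-3-methoxyphenyl](hydroxy)methyl}-4-{[(tert-butyldiphenylsilyl)oxy]methyl}oxolan-3-ol as both C7 epimers
Conditions: NaBH4, MeOH/THF, 0 °C
Reagents that add atoms: none
Why: Borohydride reduction of the aryl ketone to the carbinol; either C7 epimer serves because the centre is removed two steps later.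

Step 14
Reactants: 21 (3S,4R,5S)-5-[4-(benzyloxy)-3-methoxyphenyl]-3-{[4-(benzyloxy)-3-methoxyphenyl](hydroxy)methyl}-4-{[(tert-butyldiphenylsilyl)oxy]methyl}oxolan-3-ol
Product: 22 (5S,8S,9R)-4,8-bis[4-(benzyloxy)-3-methoxyphenyl]-9-{[(tert-butyldiphenylsilyl)oxy]methyl}-1,3,7-trioxaspiro[4.4]nonane-2-thione (cyclic thionocarbonate across the C4 and C7 oxygens)
Conditions: 1,1'-thiocarbonyldiimidazole, DMAP, toluene, 100 °C
Reagents that add atoms: 1,1'-thiocarbonyldiimidazole, S=C(n1ccnc1)n1ccnc1
Why: Thiocarbonylation of the secondary hydroxyl followed by closure by the neighbouring tertiary hydroxyl gives the five-membered cyclic thionocarbonate, the usual derivative of a vicinal diol for radical deoxygenation; C4 is not involved.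

Step 15
Reactants: 22 (5S,8S,9R)-4,8-bis[4-(benzyloxy)-3-methoxyphenyl]-9-{[(tert-butyldiphenylsilyl)oxy]methyl}-1,3,7-trioxaspiro[4.4]nonane-2-thione
Product: 24 (3S,4R,5S)-5-[4-(benzyloxy)-3-methoxyphenyl]-3-{[4-(benzyloxy)-3-methoxyphenyl]methyl}-4-(hydroxymethyl)oxolan-3-ol, via stannyl thiocarbonate 23 (not isolated)
Conditions: Bu3SnH, AIBN (cat.), toluene, 100 °C; then Bu4NF, THF, rt; aq NH4Cl
Reagents that add atoms: none
Why: Radical deoxygenation of a cyclic thionocarbonate (Barton–McCombie type): the stannyl radical adds to sulfur and the adduct fragments at C7–O, which gives the benzylic radical in preference to the tertiary alkyl one, and hydrogen transfer from Bu3SnH makes C7 a methylene group without any cationic intermediate; fluoride then takes tin from sulfur (the thiocarbonate loses COS on protonation) and cleaves the silyl ether, with C4 untouched throughout.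

Step 16
Reactants: 24 (3S,4R,5S)-5-[4-(benzyloxy)-3-methoxyphenyl]-3-{[4-(benzyloxy)-3-methoxyphenyl]methyl}-4-(hydroxymethyl)oxolan-3-ol
Product: 25 [(2S,3R,4S)-2-[4-(benzyloxy)-3-methoxyphenyl]-4-{[4-(benzyloxy)-3-methoxyphenyl]methyl}-4-hydroxyoxolan-3-yl]methyl acetate
Conditions: Ac2O, pyridine, CH2Cl2, 0 °C
Reagents that add atoms: acetic anhydride, CC(=O)OC(C)=O
Why: Acetylation with Ac2O/pyridine distinguishes the primary C6 hydroxyl from the tertiary C4 hydroxyl, which does not acylate without a nucleophilic catalyst; the phenols are still benzylated.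

Step 17
Reactants: 25 [(2S,3R,4S)-2-[4-(benzyloxy)-3-methoxyphenyl]-4-{[4-(benzyloxy)-3-methoxyphenyl]methyl}-4-hydroxyoxolan-3-yl]methyl acetate
Product: 26 [(2S,3R,4S)-4-hydroxy-2-(4-hydroxy-3-methoxyphenyl)-4-[(4-hydroxy-3-methoxyphenyl)methyl]oxolan-3-yl]methyl acetate (olivil monoacetate)
Conditions: H2 (1 atm), 10% Pd/C, EtOAc, rt, stopped after 2 equiv H2
Reagents that add atoms: none
Why: Hydrogenolysis of the two aryl benzyl ethers in a neutral solvent; aryl benzyl ethers are cleaved much faster than the cyclic benzylic C2–O1 bond, and the acetate and tertiary alcohol are inert.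

## Compound list

1 | (S)-4-benzyloxazolidin-2-one | O=C1N[C@@H](Cc2ccccc2)CO1 | starting material
2 | pent-4-enoyl chloride | C=CCCC(=O)Cl | starting material
3 | (S)-4-benzyl-3-(pent-4-enoyl)oxazolidin-2-one | C=CCCC(=O)N1[C@@H](Cc2ccccc2)COC1=O | intermediate
4 | 4-(benzyloxy)-3-methoxybenzaldehyde | COc1cc(C=O)ccc1OCc1ccccc1 | starting material
5 | (S)-4-benzyl-3-{(S)-2-[(S)-[4-(benzyloxy)-3-methoxyphenyl](hydroxy)methyl]pent-4-enoyl}oxazolidin-2-one | O[C@H](c1ccc(OCc2ccccc2)c(OC)c1)[C@H](CC=C)C(=O)N1[C@@H](Cc2ccccc2)COC1=O | intermediate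
6 | (1S,2R)-1-[4-(benzyloxy)-3-methoxyphenyl]-2-(prop-2-en-1-yl)propane-1,3-diol | O[C@H](c1ccc(OCc2ccccc2)c(OC)c1)[C@H](CC=C)CO | intermediate
7 | (1S,2R)-1-[4-(benzyloxy)-3-methoxyphenyl]-2-{[(tert-butyldiphenylsilyl)oxy]methyl}pent-4-en-1-ol | O[C@H](c1ccc(OCc2ccccc2)c(OC)c1)[C@H](CC=C)CO[Si](c1ccccc1)(c1ccccc1)C(C)(C)C | intermediate
8 | 2-(trimethylsilyl)ethoxymethyl chloride | C[Si](C)(C)CCOCCl | starting material
9 | tert-butyl{[(2R)-2-{(S)-[4-(benzyloxy)-3-methoxyphenyl]{[2-(trimethylsilyl)ethoxy]methoxy}methyl}pent-4-en-1-yl]oxy}diphenylsilane | C[Si](C)(C)CCOCO[C@H](c1ccc(OCc2ccccc2)c(OC)c1)[C@H](CC=C)CO[Si](c1ccccc1)(c1ccccc1)C(C)(C)C | intermediate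
10 | (3R,4S)-4-[4-(benzyloxy)-3-methoxyphenyl]-3-{[(tert-butyldiphenylsilyl)oxy]methyl}-4-{[2-(trimethylsilyl)ethoxy]methoxy}butanal | C[Si](C)(C)CCOCO[C@H](c1ccc(OCc2ccccc2)c(OC)c1)[C@H](CC=O)CO[Si](c1ccccc1)(c1ccccc1)C(C)(C)C | intermediate
11 | 4-bromo-2-methoxyphenol | COc1cc(Br)ccc1O | starting material
12 | 1-(benzyloxy)-4-bromo-2-methoxybenzene | COc1cc(Br)ccc1OCc1ccccc1 | intermediate
13 | [4-(benzyloxy)-3-methoxyphenyl]lithium | [Li]c1ccc(OCc2ccccc2)c(OC)c1 | intermediate (not isolated)
14 | (3R,4S)-1,4-bis[4-(benzyloxy)-3-methoxyphenyl]-3-{[(tert-butyldiphenylsilyl)oxy]methyl}-4-{[2-(trimethylsilyl)ethoxy]methoxy}butan-1-ol (C1 epimers) | C[Si](C)(C)CCOCO[C@H](c1ccc(OCc2ccccc2)c(OC)c1)[C@H](CC(O)c1ccc(OCc2ccccc2)c(OC)c1)CO[Si](c1ccccc1)(c1ccccc1)C(C)(C)C | intermediate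
15 | (3R,4S)-1,4-bis[4-(benzyloxy)-3-methoxyphenyl]-3-{[(tert-butyldiphenylsilyl)oxy]methyl}-4-{[2-(trimethylsilyl)ethoxy]methoxy}butan-1-one | C[Si](C)(C)CCOCO[C@H](c1ccc(OCc2ccccc2)c(OC)c1)[C@H](CC(=O)c1ccc(OCc2ccccc2)c(OC)c1)CO[Si](c1ccccc1)(c1ccccc1)C(C)(C)C | intermediate
16 | 2-(trifluoroacetyl) derivative of 15 (1,3-diketone, C2 of the butanone not defined) | C[Si](C)(C)CCOCO[C@H](c1ccc(OCc2ccccc2)c(OC)c1)[C@H](C(C(=O)C(F)(F)F)C(=O)c1ccc(OCc2ccccc2)c(OC)c1)CO[Si](c1ccccc1)(c1ccccc1)C(C)(C)C | intermediate (not isolated)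
17 | (3R,4S)-1,4-bis[4-(benzyloxy)-3-methoxyphenyl]-3-{[(tert-butyldiphenylsilyl)oxy]methyl}-2-diazo-4-{[2-(trimethylsilyl)ethoxy]methoxy}butan-1-one | C[Si](C)(C)CCOCO[C@H](c1ccc(OCc2ccccc2)c(OC)c1)[C@H](C(=[N+]=[N-])C(=O)c1ccc(OCc2ccccc2)c(OC)c1)CO[Si](c1ccccc1)(c1ccccc1)C(C)(C)C | intermediate
18 | six-membered oxonium ylide (1,3-dioxan-1-ium ylide; O+ bears the 2-(trimethylsilyl)ethyl group, C4 is the aroyl-stabilised carbanion) | C[Si](C)(C)CC[O+]1CO[C@H](c2ccc(OCc3ccccc3)c(OC)c2)[C@@H](CO[Si](c2ccccc2)(c2ccccc2)C(C)(C)C)[C-]1C(=O)c1ccc(OCc2ccccc2)c(OC)c1 | intermediate (not isolated)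
19 | {(3S,4R,5S)-5-[4-(benzyloxy)-3-methoxyphenyl]-4-{[(tert-butyldiphenylsilyl)oxy]methyl}-3-[2-(trimethylsilyl)ethoxy]oxolan-3-yl}[4-(benzyloxy)-3-methoxyphenyl]methanone | COc1c(OCc2ccccc2)ccc(c1)C(=O)[C@@]2(OCC[Si](C)(C)C)CO[C@H](c3ccc(OCc4ccccc4)c(OC)c3)[C@H]2CO[Si](c5ccccc5)(c6ccccc6)C(C)(C)C | intermediate
20 | [(3S,4R,5S)-5-[4-(benzyloxy)-3-methoxyphenyl]-4-{[(tert-butyldiphenylsilyl)oxy]methyl}-3-hydroxyoxolan-3-yl][4-(benzyloxy)-3-methoxyphenyl]methanone | COc1c(OCc2ccccc2)ccc(c1)C(=O)[C@@]2(O)CO[C@H](c3ccc(OCc4ccccc4)c(OC)c3)[C@H]2CO[Si](c5ccccc5)(c6ccccc6)C(C)(C)C | intermediate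
21 | (3S,4R,5S)-5-[4-(benzyloxy)-3-methoxyphenyl]-3-{[4-(benzyloxy)-3-methoxyphenyl](hydroxy)methyl}-4-{[(tert-butyldiphenylsilyl)oxy]methyl}oxolan-3-ol (C7 epimers) | COc1c(OCc2ccccc2)ccc(c1)C(O)[C@@]2(O)CO[C@H](c3ccc(OCc4ccccc4)c(OC)c3)[C@H]2CO[Si](c5ccccc5)(c6ccccc6)C(C)(C)C | intermediate
22 | (5S,8S,9R)-4,8-bis[4-(benzyloxy)-3-methoxyphenyl]-9-{[(tert-butyldiphenylsilyl)oxy]methyl}-1,3,7-trioxaspiro[4.4]nonane-2-thione (C4 of the spirocycle, i.e. C7, as both epimers) | COc1c(OCc2ccccc2)ccc(c1)C1OC(=S)O[C@@]12CO[C@H](c3ccc(OCc4ccccc4)c(OC)c3)[C@H]2CO[Si](c5ccccc5)(c6ccccc6)C(C)(C)C | intermediate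
23 | O-[(3S,4R,5S)-5-[4-(benzyloxy)-3-methoxyphenyl]-3-{[4-(benzyloxy)-3-methoxyphenyl]methyl}-4-{[(tert-butyldiphenylsilyl)oxy]methyl}oxolan-3-yl] S-(tributylstannyl) thiocarbonate | COc1c(OCc2ccccc2)ccc(c1)C[C@@]2(OC(=O)S[Sn](CCCC)(CCCC)CCCC)CO[C@H](c3ccc(OCc4ccccc4)c(OC)c3)[C@H]2CO[Si](c5ccccc5)(c6ccccc6)C(C)(C)C | intermediate (not isolated)
24 | (3S,4R,5S)-5-[4-(benzyloxy)-3-methoxyphenyl]-3-{[4-(benzyloxy)-3-methoxyphenyl]methyl}-4-(hydroxymethyl)oxolan-3-ol | COc1c(OCc2ccccc2)ccc(c1)C[C@@]2(O)CO[C@H](c3ccc(OCc4ccccc4)c(OC)c3)[C@H]2CO | intermediate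
25 | [(2S,3R,4S)-2-[4-(benzyloxy)-3-methoxyphenyl]-4-{[4-(benzyloxy)-3-methoxyphenyl]methyl}-4-hydroxyoxolan-3-yl]methyl acetate | COc1c(OCc2ccccc2)ccc(c1)C[C@@]2(O)CO[C@H](c3ccc(OCc4ccccc4)c(OC)c3)[C@H]2COC(C)=O | intermediate
26 | [(2S,3R,4S)-4-hydroxy-2-(4-hydroxy-3-methoxyphenyl)-4-[(4-hydroxy-3-methoxyphenyl)methyl]oxolan-3-yl]methyl acetate (olivil monoacetate) | COc1cc(C[C@@]2(O)CO[C@H](c3ccc(O)c(OC)c3)[C@H]2COC(C)=O)ccc1O | target

## Step count and risks

Total: 17 steps. Longest linear sequence: 16 steps (steps 1–6 and 8–17, from 1 to 26); step 7 is a one-step side branch.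

**Step 11 (key step, proposed new method).** The carbenoid can be lost before the ylide forms, by 1,2-hydride migration from C3 to the carbenoid carbon or by 1,5-insertion into the doubly activated acetal C–H. The ylide itself can go astray by [1,4]-shift of C5 to the enolate oxygen or by β-elimination across the silylethyl group. Face selectivity at C4 can erode if the pair leaves the solvent cage before recombining. A switch to copper bis(hexafluoroacetylacetonate), Cu(C5HF6O2)2, would be the first change of conditions. The fallback changes the approach and uses only known reactions. It sets out from ketone 15 and comes back at 20. The lithium enolate of 15 is treated with Eschenmoser's salt, and methylation and elimination give the enone F1. Catalytic OsO4 with N-methylmorpholine N-oxide dihydroxylates the 1,1-disubstituted alkene to the diol F2; here the C4 carbinol is set by face selection next to C3, or by a chiral ligand on osmium, with separation of the epimer if needed. Camphorsulfonic acid in CH2Cl2 then ionises the benzylic C2–O bond, and the primary C5 hydroxyl closes 5-exo onto the benzylic cation to give the thermodynamically preferred 2,3-trans oxolane 20.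

**Step 10.** C-Trifluoroacetylation of the β-branched C4 methylene may be incomplete or reverse on work-up, so that diazo transfer stalls at the ketone. The fallback sets out from 15 and comes back at 17. Nitrosation of the potassium enolate with isoamyl nitrite gives the α-oximino ketone F3, and chloramine (NH2Cl from aqueous ammonia and NaOCl) converts the oxime into the diazo ketone 17 (Forster reaction). The N2 unit is thus built on C4 and not transferred from an azide.

**Step 12.** The Lewis acid may open the benzylic C2–O1 bond (epimerisation at C2 or ring-opened by-products), may promote an acyloin-type ring-enlarging shift of the freed α-ketol, or may partly remove the silyl ether on C6. The fallback sets out from 19 and comes back at 24 without any acid. NaBH4 reduces 19 to the carbinol F4; NaH, CS2 and MeI give the xanthate F5; Bu3SnH/AIBN gives the deoxygenated ether F6. Fluoride under forcing conditions (Bu4NF in DMPU at about 80 °C) then removes the silyl ether and the 2-(trimethylsilyl)ethyl group by β-elimination, to give 24.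

**Step 15.** The thionocarbonate radical adduct may fragment at the wrong C–O bond, the tin thiocarbonate may release the tertiary alcohol sluggishly, or the freed C6 alkoxide may attack the thiocarbonate. The fallback sets out from 21 and comes back at 24. Phenyl chlorothionoformate and pyridine acylate only the secondary C7 hydroxyl, to the O-phenyl thionocarbonate F7. Bu3SnH/AIBN cleaves the only activated C–O bond to give the silyl ether F8 with the C4 hydroxyl free, and Bu4NF then gives 24.

## Further compounds

F1 | step 11 | (3R,4S)-1,4-bis[4-(benzyloxy)-3-methoxyphenyl]-3-{[(tert-butyldiphenylsilyl)oxy]methyl}-2-methylidene-4-{[2-(trimethylsilyl)ethoxy]methoxy}butan-1-one | C[Si](C)(C)CCOCO[C@H](c1ccc(OCc2ccccc2)c(OC)c1)[C@H](C(=C)C(=O)c1ccc(OCc2ccccc2)c(OC)c1)CO[Si](c1ccccc1)(c1ccccc1)C(C)(C)C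
F2 | step 11 | (2S,3R,4S)-1,4-bis[4-(benzyloxy)-3-methoxyphenyl]-3-{[(tert-butyldiphenylsilyl)oxy]methyl}-2-hydroxy-2-(hydroxymethyl)-4-{[2-(trimethylsilyl)ethoxy]methoxy}butan-1-one | C[Si](C)(C)CCOCO[C@H](c1ccc(OCc2ccccc2)c(OC)c1)[C@H]([C@](O)(CO)C(=O)c1ccc(OCc2ccccc2)c(OC)c1)CO[Si](c1ccccc1)(c1ccccc1)C(C)(C)C
F3 | step 10 | (3R,4S)-1,4-bis[4-(benzyloxy)-3-methoxyphenyl]-3-{[(tert-butyldiphenylsilyl)oxy]methyl}-2-(hydroxyimino)-4-{[2-(trimethylsilyl)ethoxy]methoxy}butan-1-one | C[Si](C)(C)CCOCO[C@H](c1ccc(OCc2ccccc2)c(OC)c1)[C@H](C(=NO)C(=O)c1ccc(OCc2ccccc2)c(OC)c1)CO[Si](c1ccccc1)(c1ccccc1)C(C)(C)C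
F4 | step 12 | [4-(benzyloxy)-3-methoxyphenyl]{(3S,4R,5S)-5-[4-(benzyloxy)-3-methoxyphenyl]-4-{[(tert-butyldiphenylsilyl)oxy]methyl}-3-[2-(trimethylsilyl)ethoxy]oxolan-3-yl}methanol (C7 epimers) | COc1c(OCc2ccccc2)ccc(c1)C(O)[C@@]2(OCC[Si](C)(C)C)CO[C@H](c3ccc(OCc4ccccc4)c(OC)c3)[C@H]2CO[Si](c5ccccc5)(c6ccccc6)C(C)(C)C
F5 | step 12 | O-{[4-(benzyloxy)-3-methoxyphenyl]{(3S,4R,5S)-5-[4-(benzyloxy)-3-methoxyphenyl]-4-{[(tert-butyldiphenylsilyl)oxy]methyl}-3-[2-(trimethylsilyl)ethoxy]oxolan-3-yl}methyl} S-methyl dithiocarbonate | COc1c(OCc2ccccc2)ccc(c1)C(OC(=S)SC)[C@@]2(OCC[Si](C)(C)C)CO[C@H](c3ccc(OCc4ccccc4)c(OC)c3)[C@H]2CO[Si](c5ccccc5)(c6ccccc6)C(C)(C)C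
F6 | step 12 | tert-butyl{[(2S,3R,4S)-2-[4-(benzyloxy)-3-methoxyphenyl]-4-{[4-(benzyloxy)-3-methoxyphenyl]methyl}-4-[2-(trimethylsilyl)ethoxy]oxolan-3-yl]methoxy}diphenylsilane | COc1c(OCc2ccccc2)ccc(c1)C[C@@]2(OCC[Si](C)(C)C)CO[C@H](c3ccc(OCc4ccccc4)c(OC)c3)[C@H]2CO[Si](c5ccccc5)(c6ccccc6)C(C)(C)C
F7 | step 15 | O-{[4-(benzyloxy)-3-methoxyphenyl][(3S,4R,5S)-5-[4-(benzyloxy)-3-methoxyphenyl]-4-{[(tert-butyldiphenylsilyl)oxy]methyl}-3-hydroxyoxolan-3-yl]methyl} O-phenyl thiocarbonate | COc1c(OCc2ccccc2)ccc(c1)C(OC(=S)Oc7ccccc7)[C@@]2(O)CO[C@H](c3ccc(OCc4ccccc4)c(OC)c3)[C@H]2CO[Si](c5ccccc5)(c6ccccc6)C(C)(C)C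
F8 | step 15 | (3S,4R,5S)-5-[4-(benzyloxy)-3-methoxyphenyl]-3-{[4-(benzyloxy)-3-methoxyphenyl]methyl}-4-{[(tert-butyldiphenylsilyl)oxy]methyl}oxolan-3-ol | COc1c(OCc2ccccc2)ccc(c1)C[C@@]2(O)CO[C@H](c3ccc(OCc4ccccc4)c(OC)c3)[C@H]2CO[Si](c5ccccc5)(c6ccccc6)C(C)(C)C
A1 | alternative 1 | [(2S,3R,4S)-2-[4-(benzyloxy)-3-methoxyphenyl]-4-{[4-(benzyloxy)-3-methoxyphenyl]methyl}-4-hydroxyoxolan-3-yl]methyl acetate (identical with 25) | COc1c(OCc2ccccc2)ccc(c1)C[C@@]2(O)CO[C@H](c3ccc(OCc4ccccc4)c(OC)c3)[C@H]2COC(C)=O
A2 | alternative 1 | [(2S,3R)-2-[4-(benzyloxy)-3-methoxyphenyl]-4-methylideneoxolan-3-yl]methyl acetate | C=C1CO[C@H](c2ccc(OCc3ccccc3)c(OC)c2)[C@H]1COC(C)=O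
A3 | alternative 1 | [4-(benzyloxy)-3-methoxyphenyl]hydrazine | NNc1ccc(OCc2ccccc2)c(OC)c1
A4 | alternative 2 | (3S,4R,5S)-5-[4-(benzyloxy)-3-methoxyphenyl]-3-{[4-(benzyloxy)-3-methoxyphenyl]methyl}-4-(2-oxo-1,3-oxazolidine-3-carbonyl)oxolan-3-yl acetate | COc1c(OCc2ccccc2)ccc(c1)C[C@@]2(OC(C)=O)CO[C@H](c3ccc(OCc4ccccc4)c(OC)c3)[C@H]2C(=O)N1CCOC1=O
A5 | alternative 2 | (E)-1-[4-(benzyloxy)-3-methoxyphenyl]-4-oxo-4-(2-oxo-1,3-oxazolidin-3-yl)but-2-en-2-yl acetate | CC(=O)O/C(Cc1ccc(OCc2ccccc2)c(OC)c1)=C/C(=O)N1CCOC1=O
A6 | alternative 2 | {[[4-(benzyloxy)-3-methoxyphenyl](chloro)methoxy]methyl}trimethylsilane | C[Si](C)(C)COC(Cl)c1ccc(OCc2ccccc2)c(OC)c1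
A7 | alternative 3 | cis-fused 3,7-dioxabicyclo[3.3.0]octane with bridgehead hydroxyl at C4, the 4-(benzyloxy)-3-methoxyphenyl group on C7 and a 3-methoxy-4-(methanesulfonyloxy)phenyl group on C2 | COc1c(OCc2ccccc2)ccc(c1)[C@@H]3[C@@]2(O)CO[C@H](c4ccc(OS(C)(=O)=O)c(OC)c4)[C@H]2CO3
A8 | alternative 3 | (4R,5S)-4-({[4-(benzyloxy)-3-methoxyphenyl]methoxy}methyl)-5-[3-methoxy-4-(methanesulfonyloxy)phenyl]oxolan-3-one | O=C1CO[C@H](c2ccc(OS(C)(=O)=O)c(OC)c2)[C@H]1COCc1ccc(OCc2ccccc2)c(OC)c1
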